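**Retrosynthetic overview**

1. Atom labels: five-membered ring C1(OAc)–C2H2–C3(CH3)–C9H–C10(OH)(i-Pr); seven-membered ring C3–C4(OH)–C5H2–C6(CH3)=C7H–C8(O-aroyl)–C9. The strategy rests on C3: it carries a methyl and the ring methylene C2, formally the two carbons of a gem-dimethyl group, and C2 lies 1,5 to C1 along C1–C10–C9–C3–C2.
2. Key disconnection C1–C2: a rhodium carbene made from a diazoacetyl group on C9 (C10=O, C1=N2) inserts into a C–H bond of the cis methyl of a 3,3-dimethylcycloheptane whose C4 and C7 are ketal carbons and whose C8 oxygen is a silyl ether. This closes the five-membered ring, cis-fused.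
3. After it: C10 ketone → enol triflate → isopropyl coupling → α-face dihydroxylation and C1 acetylation; C7 ketal → ketone → enol triflate → C6=C7; C4 ketal → ketone, reduced by hydride delivered from O8 with the silyloxybenzoyl group landing on O8; desilylation.
4. Before it: the seven-membered ring by ring-closing metathesis (C6=C7) of an auxiliary-controlled syn-aldol adduct (C8–C9 bond, both stereocentres) of acrolein with an imide built from 2,2-dimethylsuccinic anhydride; the C7 oxygen by hydroboration.
5. Ring order: seven-membered ring (step 6), then five-membered ring (step 13).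

Key step: step 13

Remark: α is the face of the carbocycle that carries H9 (and, from 21 on, the C3 methyl), β the opposite face; descriptors in names of ring compounds use the atom labels above.
Assumption: the C6 configuration drawn for 15–26 is the one expected from α-face hydroboration; it has no consequence because C6 becomes sp2 in step 17.

**Route**

Step 1
Reactants: 1 2,2-dimethylsuccinic anhydride; 2 (R)-4-benzyl-1,3-oxazolidin-2-one
Product: 3 imide acid (oxazolidinone on C10, free acid on C4)
Conditions: Et3N, LiCl, DMAP (cat.), THF, 0 °C → rt; aq. HCl work-up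
Reagents that add atoms: none
Why: N-acylation of the oxazolidinone by ring opening of the cyclic anhydride (DMAP acyl transfer) should occur at the carbonyl next to the CH2 group, because the carbonyl on the quaternary carbon is shielded, so the remaining acid is the C4 carboxyl on C3.

Step 2
Reactants: 3 imide acid; 4 trimethyl(2-methylprop-2-en-1-yl)silane
Product: 6 methallyl ketone imide, via acid chloride 5 (not isolated)
Conditions: (COCl)2, DMF (cat.), CH2Cl2, 0 °C → rt, evaporate; then 4, TiCl4, CH2Cl2, −78 °C
Reagents that add atoms: none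
Why: Acid chloride formation followed by Lewis-acid-promoted acylation of the allylsilane (Sakurai-type SE2′ substitution) attaches C5–C6 to C4 and leaves the methallyl alkene out of conjugation at −78 °C, the imide being inert to both operations.

Step 3
Reactants: 6 methallyl ketone imide
Product: 7 dioxolane imide
Conditions: (Me3SiOCH2)2, Me3SiOTf (cat.), CH2Cl2, −78 → −20 °C
Reagents that add atoms: 1,2-bis(trimethylsilyloxy)ethane, C[Si](C)(C)OCCO[Si](C)(C)C
Why: Noyori ketalisation (silyl triflate catalysis, no water, low temperature) should convert the hindered C4 ketone into its dioxolane without moving the β,γ-alkene, which removes the second enolisable site before the aldol reaction and blocks C4 for the key step.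

Step 4
Reactants: 7 dioxolane imide; 8 acrolein
Product: 10 syn-aldol adduct (C9 R, C8 S), via boron enolate 9 (not isolated)
Conditions: n-Bu2BOTf, i-Pr2NEt, CH2Cl2, −78 → 0 °C; then 8, −78 → 0 °C; then pH 7 buffer, MeOH, H2O2, 0 °C
Reagents that add atoms: none
Why: Evans syn-aldol reaction: the Z-boron enolate reacts through a closed chair (Zimmerman–Traxler) transition state on the enolate face away from the benzyl group of the (R)-auxiliary, which sets C9 (R) and C8 (S) in the syn relationship that becomes the cis arrangement of C8–O and the C9 side chain in the ring.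

Step 5
Reactants: 10 syn-aldol adduct
Product: 11 silyl ether of the aldol adduct
Conditions: TBSOTf, 2,6-lutidine, CH2Cl2, −78 °C
Reagents that add atoms: tert-butyldimethylsilyl trifluoromethanesulfonate, CC(C)(C)[Si](C)(C)OS(=O)(=O)C(F)(F)F
Why: Silylation of the secondary aldol hydroxyl with the silyl triflate at −78 °C outruns retro-aldol cleavage, spares the dioxolane and installs the bulky, weakly nucleophilic C8 protecting group wanted in the key step.

Step 6
Reactants: 11 silyl ether of the aldol adduct
Product: 12 cycloheptene imide (C6=C7)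
Conditions: second-generation Grubbs catalyst RuCl2(=CHPh)(PCy3)(H2IMes) (5 mol %), CH2Cl2 (5 mM), 40 °C
Reagents that add atoms: none
Why: Ring-closing metathesis between the vinyl group on C8 and the 1,1-disubstituted methallyl alkene should close the seven-membered ring as the trisubstituted C6=C7 alkene, helped by the fully substituted C3 and C4 (gem-disubstituent effect) and driven by loss of ethene.

Step 7
Reactants: 12 cycloheptene imide
Product: 13 benzyl ester
Conditions: BnOH, n-BuLi, THF, −78 → 0 °C; aq. NH4Cl
Reagents that add atoms: benzyl alcohol (used as its lithium alkoxide), OCc1ccccc1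
Why: Transesterification of the N-acyl oxazolidinone with lithium benzyloxide (attack at the exocyclic carbonyl) removes the auxiliary at low temperature, where β-elimination of the silyloxy group should not compete, and gives an ester that tolerates borane and is later cleaved under neutral conditions.

Step 8
Reactants: 13 benzyl ester
Product: 15 C7 alcohol (7α-OH, 6β-CH3), via alkylborane 14 (not isolated)
Conditions: BH3·THF, THF, 0 °C → rt; then NaOH, H2O2, 0 °C
Reagents that add atoms: hydrogen peroxide, OO
Why: Hydroboration–oxidation places boron on the less substituted C7 and adds from the α face, away from the β silyloxy group on C8 and the β ester on C9, so that C7–OH is α and the C6 methyl β (both centres are removed later).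

Step 9
Reactants: 15 C7 alcohol
Product: 16 C7 ketone
Conditions: Dess–Martin periodinane, NaHCO3, CH2Cl2, rt
Reagents that add atoms: none
Why: Dess–Martin oxidation of the secondary alcohol under buffered conditions gives the C7 ketone without touching the silyl ether, the dioxolane or the C8 stereocentre.

Step 10
Reactants: 16 C7 ketone
Product: 17 C7 dimethyl ketal
Conditions: MeOSiMe3, Me3SiOTf (cat.), CH2Cl2, −78 → −30 °C
Reagents that add atoms: methoxytrimethylsilane, CO[Si](C)(C)C
Why: Noyori ketalisation with the alkoxysilane masks the C7 ketone as an acyclic dimethyl ketal, chosen because it can later be hydrolysed beside the C4 dioxolane, and at low temperature neither the silyl ether nor the α stereocentre C8 should be affected.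

Step 11
Reactants: 17 C7 dimethyl ketal
Product: 18 carboxylic acid
Conditions: H2 (1 atm), Pd/C, EtOAc, rt
Reagents that add atoms: none
Why: Hydrogenolysis of the benzyl ester frees the hindered C10 acid under neutral conditions that spare both ketals and the silyl ether.

Step 12
Reactants: 18 carboxylic acid
Product: 20 diazoketone (precursor of the key step), via acid chloride 19 (not isolated)
Conditions: Me2C=C(Cl)NMe2, CH2Cl2, 0 °C → rt; then CH2N2 (excess), Et2O, 0 °C
Reagents that add atoms: diazomethane, C=[N+]=[N-]
Why: The neutral α-chloroenamine gives the acid chloride without HCl, and acylation of diazomethane (Arndt–Eistert-type diazoketone synthesis, second equivalent as HCl scavenger) gives the diazoketone with no base present that could form a ketene or eliminate the β-silyloxy group.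

Step 13
Reactants: 20 diazoketone
Product: 21 cis-fused bicyclic ketone (C10=O, new C1–C2 bond)
Conditions: Rh2(O2CC3F7)4 (1 mol %), CH2Cl2, rt, slow addition of 20 (final 5 mM)
Reagents that add atoms: none
Why: Loss of N2 from 20 at the dirhodium core gives an electrophilic rhodium carbene at C1, which inserts through a concerted three-centre transition state into a C–H bond of a C3 methyl group and so forms the C1–C2 bond; the closest known reaction type is the rhodium-carboxylate-catalysed 1,5 C–H insertion of α-diazoketones to cyclopentanones, which is documented for methyl C–H bonds although these are the least reactive class. The cyclopentanone (C1, C2, C3, C9, C10) is closed in the 1,5 mode across the C3–C9 bond as a cis-fused bicyclo[5.3.0]decanone. The new stereocentre C3 is set by which methyl reacts: the five-ring transition state needs a small C10–C9–C3–CH3 dihedral angle, which the methyl cis to the side chain (β) reaches without distorting the cycloheptane, so the remaining methyl ends up α, cis to H9, and C8 and C9 are not touched. The selectivity needed is primary 1,5 insertion over all other carbene reactions, and the substrate secures it because C4 and C7 are fully substituted ketal carbons without C–H or carbonyl oxygen, so the only 1,5 C–H bonds are those of the two methyls, while C8–H is 1,4 and the C5–H and C6–H bonds are 1,6 and transannular. The perfluorobutyrate ligands make the carbene electrophilic enough for a primary C–H bond and slow addition at high dilution suppresses dimerisation; ylide formation at the ketal or silyl ether oxygens and insertion into the trans methyl remain the competing paths.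

Step 14
Reactants: 21 cis-fused bicyclic ketone
Product: 23 C10 enol triflate, via potassium enolate 22 (not isolated)
Conditions: KN(SiMe3)2, THF, −78 °C; then PhNTf2, −78 → 0 °C
Reagents that add atoms: N-phenylbis(trifluoromethanesulfonimide), O=S(=O)(N(c1ccccc1)S(=O)(=O)C(F)(F)F)C(F)(F)F
Why: Kinetic deprotonation with the bulky amide should take place at the C1 methylene and not at the hindered C9 methine (whose enolate could expel the C8 silyloxy group), and O-sulfonylation of the enolate gives the C10=C1 enol triflate.

Step 15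
Reactants: 23 C10 enol triflate; 24 isopropylmagnesium chloride
Product: 25 isopropyl cyclopentene
Conditions: Fe(acac)3 (5 mol %), THF/NMP, −30 °C
Reagents that add atoms: none
Why: Iron-catalysed cross-coupling of the alkenyl triflate with the secondary alkyl Grignard reagent is fast at low temperature and tolerates ketals and silyl ethers, giving the C10 isopropyl alkene with the double bond fixed at C10=C1.

Step 16
Reactants: 25 isopropyl cyclopentene
Product: 26 C7 ketone (C4 dioxolane kept)
Conditions: oxalic acid (10% aq.) on SiO2, CH2Cl2, rt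
Reagents that add atoms: water, O
Why: Acid-catalysed ketal hydrolysis under very mild conditions should cleave the acyclic dimethyl ketal at C7 while the cyclic dioxolane at C4 and the silyl ether survive.

Step 17
Reactants: 26 C7 ketone
Product: 28 C7 enol triflate (C6=C7), via potassium enolate 27 (not isolated)
Conditions: KN(SiMe3)2, THF, −78 → −40 °C; then PhNTf2
Reagents that add atoms: N-phenylbis(trifluoromethanesulfonimide), O=S(=O)(N(c1ccccc1)S(=O)(=O)C(F)(F)F)C(F)(F)F
Why: Enolate formation and O-triflation: the α-silyloxy C8–H is not removed under kinetic conditions, so deprotonation at C6 gives the tetrasubstituted C6=C7 enol triflate, an electron-poor alkene that will not react with OsO4 in the next step.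

Step 18
Reactants: 28 C7 enol triflate
Product: 29 1α,10α-diol
Conditions: OsO4 (2 mol %), N-methylmorpholine N-oxide, acetone/H2O, rt
Reagents that add atoms: N-methylmorpholine N-oxide, C[N+]1([O-])CCOCC1; water, O
Why: Catalytic cis-dihydroxylation (Upjohn conditions) should take place only at the electron-rich C1=C10 alkene and from the convex α face of the cis-fused bicycle, anti to the allylic C9–C8 bond, which sets C10 (OH α, isopropyl β) and C1 (OH α) in one syn addition.

Step 19
Reactants: 29 1α,10α-diol
Product: 30 C1 acetate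
Conditions: Ac2O, pyridine, DMAP (cat.), CH2Cl2, 0 °C → rt
Reagents that add atoms: acetic anhydride, CC(=O)OC(C)=O
Why: DMAP-catalysed acylation esterifies the secondary C1 hydroxyl only, the tertiary C10 hydroxyl being unreactive under these conditions.

Step 20
Reactants: 30 C1 acetate
Product: 31 C4 ketone (enol triflate kept)
Conditions: PPTS, acetone/H2O (5:1), 55 °C
Reagents that add atoms: water, O
Why: Acid-catalysed hydrolysis of the hindered dioxolane is done while C6=C7 still carries the triflate, so that neither an allylic cation at C8 nor migration of the alkene into conjugation with the new ketone is possible.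

Step 21
Reactants: 31 C4 ketone
Product: 32 C6=C7 alkene
Conditions: Pd(PPh3)4 (5 mol %), n-Bu3SnH, LiCl, THF, rt → 50 °C
Reagents that add atoms: none
Why: Palladium-catalysed reduction of the enol triflate with the tin hydride (oxidative addition, tin-to-palladium hydride transfer, reductive elimination) replaces OTf by H under neutral conditions, so no base is present to move the alkene into conjugation with the C4 ketone, and the allylic silyl ether cannot ionise.

Step 22
Reactants: 32 C6=C7 alkene
Product: 33 C8 hydroxy ketone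
Conditions: HF·pyridine, pyridine, THF, 0 °C → rt
Reagents that add atoms: none
Why: Buffered fluoride desilylation frees the allylic C8 hydroxyl without base, so the β,γ-unsaturated ketone is not isomerised and the acetate does not migrate.

Step 23
Reactants: 33 C8 hydroxy ketone; 34 4-[(tert-butyldimethylsilyl)oxy]benzaldehyde
Product: 35 O8 4-silyloxybenzoate with 4α-OH
Conditions: 34 (5 equiv), SmI2 (0.3 equiv), THF, −10 °C
Reagents that add atoms: none
Why: Proposed new method: a 1,4 (transannular) version of the Evans–Tishchenko reduction, in which the samarium alkoxide of O8 adds to aldehyde 34 and the resulting hemiacetal, held on the β face where O8 lies within reach of C4 across the ring, passes its hydride to the β face of the C4 carbonyl through a seven-membered transition state and thereby becomes the O8 ester, so that C4 is set as the 4α alcohol (trans to O8) and the aroyl group is placed on O8 in the same event, whereas an external hydride would be expected to enter from the open α face; closest known reaction type: the SmI2-catalysed Evans–Tishchenko reduction of β-hydroxy ketones to anti-1,3-diol monoesters, which runs through the analogous six-membered hydride transfer.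

Step 24
Reactants: 35 O8 4-silyloxybenzoate with 4α-OH
Product: 36 target
Conditions: KHF2, MeOH, rt
Reagents that add atoms: none
Why: Bifluoride in methanol cleaves the phenolic silyl ether selectively (phenoxide is the better leaving group on silicon), leaving both esters, the allylic system and the free hydroxyls unchanged.

**Compound list**

1 | 2,2-dimethylsuccinic anhydride (3,3-dimethyloxolane-2,5-dione) | CC1(C)CC(=O)OC1=O | starting material
2 | (R)-4-benzyl-1,3-oxazolidin-2-one | O=C1N[C@H](Cc2ccccc2)CO1 | starting material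
3 | 4-[(4R)-4-benzyl-2-oxo-1,3-oxazolidin-3-yl]-2,2-dimethyl-4-oxobutanoic acid | OC(=O)C(C)(C)CC(=O)N1C(=O)OC[C@H]1Cc1ccccc1 | intermediate
4 | trimethyl(2-methylprop-2-en-1-yl)silane | CC(=C)C[Si](C)(C)C | starting material
5 | 4-[(4R)-4-benzyl-2-oxo-1,3-oxazolidin-3-yl]-2,2-dimethyl-4-oxobutanoyl chloride | ClC(=O)C(C)(C)CC(=O)N1C(=O)OC[C@H]1Cc1ccccc1 | intermediate
6 | (4R)-4-benzyl-3-(3,3,6-trimethyl-4-oxohept-6-enoyl)-1,3-oxazolidin-2-one | CC(=C)CC(=O)C(C)(C)CC(=O)N1C(=O)OC[C@H]1Cc1ccccc1 | intermediate
7 | (4R)-4-benzyl-3-{3-methyl-3-[2-(2-methylprop-2-en-1-yl)-1,3-dioxolan-2-yl]butanoyl}-1,3-oxazolidin-2-one | CC(=C)CC1(OCCO1)C(C)(C)CC(=O)N2C(=O)OC[C@H]2Cc3ccccc3 | intermediate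
8 | acrolein (prop-2-enal) | C=CC=O | starting material
9 | (Z)-di-n-butylboron enolate of 7 (O–B cis to the C3 substituent on the C9=C10 bond) | CCCCB(CCCC)O/C(=C\C(C)(C)C1(CC(C)=C)OCCO1)N2C(=O)OC[C@H]2Cc3ccccc3 | intermediate
10 | (4R)-4-benzyl-3-[(2R,3S)-3-hydroxy-2-{2-[2-(2-methylprop-2-en-1-yl)-1,3-dioxolan-2-yl]propan-2-yl}pent-4-enoyl]-1,3-oxazolidin-2-one (syn aldol; C9 R, C8 S) | CC(=C)CC1(OCCO1)C(C)(C)[C@@H](C(=O)N2C(=O)OC[C@H]2Cc3ccccc3)[C@@H](O)C=C | intermediate
11 | (4R)-4-benzyl-3-[(2R,3S)-3-(tert-butyldimethylsilyloxy)-2-{2-[2-(2-methylprop-2-en-1-yl)-1,3-dioxolan-2-yl]propan-2-yl}pent-4-enoyl]-1,3-oxazolidin-2-one | CC(=C)CC1(OCCO1)C(C)(C)[C@@H](C(=O)N2C(=O)OC[C@H]2Cc3ccccc3)[C@@H](O[Si](C)(C)C(C)(C)C)C=C | intermediate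
12 | (4R)-4-benzyl-3-{[(8S,9R)-8-(tert-butyldimethylsilyloxy)-4,4-(ethylenedioxy)-3,3,6-trimethylcyclohept-6-en-9-yl]carbonyl}-1,3-oxazolidin-2-one (C8–O and C9 side chain cis, β) | CC1(C)[C@@H](C(=O)N2C(=O)OC[C@H]2Cc3ccccc3)[C@@H](O[Si](C)(C)C(C)(C)C)C=C(C)CC14OCCO4 | intermediate
13 | benzyl (8S,9R)-8-(tert-butyldimethylsilyloxy)-4,4-(ethylenedioxy)-3,3,6-trimethylcyclohept-6-ene-9-carboxylate | CC1(C)[C@@H](C(=O)OCc2ccccc2)[C@@H](O[Si](C)(C)C(C)(C)C)C=C(C)CC13OCCO3 | intermediate
14 | C7 alkylborane of 13 (BH2 on C7 α, new H on C6 α) | CC1(C)[C@@H](C(=O)OCc2ccccc2)[C@@H](O[Si](C)(C)C(C)(C)C)[C@H](B)[C@@H](C)CC13OCCO3 | intermediate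
15 | benzyl (6S,7R,8R,9R)-8-(tert-butyldimethylsilyloxy)-4,4-(ethylenedioxy)-7-hydroxy-3,3,6-trimethylcycloheptane-9-carboxylate (7α-OH, 6β-CH3, 8β-OSi, 9β-ester) | CC1(C)[C@@H](C(=O)OCc2ccccc2)[C@@H](O[Si](C)(C)C(C)(C)C)[C@H](O)[C@@H](C)CC13OCCO3 | intermediate
16 | benzyl (6S,8R,9R)-8-(tert-butyldimethylsilyloxy)-4,4-(ethylenedioxy)-3,3,6-trimethyl-7-oxocycloheptane-9-carboxylate | CC1(C)[C@@H](C(=O)OCc2ccccc2)[C@@H](O[Si](C)(C)C(C)(C)C)C(=O)[C@@H](C)CC13OCCO3 | intermediate
17 | benzyl (6S,8R,9R)-8-(tert-butyldimethylsilyloxy)-4,4-(ethylenedioxy)-7,7-dimethoxy-3,3,6-trimethylcycloheptane-9-carboxylate | CC1(C)[C@@H](C(=O)OCc2ccccc2)[C@@H](O[Si](C)(C)C(C)(C)C)C(OC)(OC)[C@@H](C)CC13OCCO3 | intermediate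
18 | (6S,8R,9R)-8-(tert-butyldimethylsilyloxy)-4,4-(ethylenedioxy)-7,7-dimethoxy-3,3,6-trimethylcycloheptane-9-carboxylic acid | CC1(C)[C@@H](C(=O)O)[C@@H](O[Si](C)(C)C(C)(C)C)C(OC)(OC)[C@@H](C)CC12OCCO2 | intermediate
19 | acid chloride of 18 | CC1(C)[C@@H](C(=O)Cl)[C@@H](O[Si](C)(C)C(C)(C)C)C(OC)(OC)[C@@H](C)CC12OCCO2 | intermediate
20 | diazoketone: (6S,8R,9R)-8-(tert-butyldimethylsilyloxy)-9-(diazoacetyl)-4,4-(ethylenedioxy)-7,7-dimethoxy-3,3,6-trimethylcycloheptane (8β-OSi and 9β-diazoacetyl cis, 6β-CH3) | CC1(C)[C@@H](C(=O)C=[N+]=[N-])[C@@H](O[Si](C)(C)C(C)(C)C)C(OC)(OC)[C@@H](C)CC12OCCO2 | intermediate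
21 | cis-fused bicyclo[5.3.0]decan-10-one: 3α-CH3, 9α-H, C4 ethylene ketal, 6β-CH3, C7 dimethyl ketal, 8β-OTBS | C1C[C@]2(C)C3(OCCO3)C[C@H](C)C(OC)(OC)[C@H](O[Si](C)(C)C(C)(C)C)[C@@H]2C1=O | intermediate
22 | potassium C10(O)=C1 enolate of 21 | [K+].[O-]C1=CC[C@]2(C)C3(OCCO3)C[C@H](C)C(OC)(OC)[C@H](O[Si](C)(C)C(C)(C)C)[C@@H]21 | intermediate
23 | C10 enol triflate (C10=C1) of 21 | FC(F)(F)S(=O)(=O)OC1=CC[C@]2(C)C3(OCCO3)C[C@H](C)C(OC)(OC)[C@H](O[Si](C)(C)C(C)(C)C)[C@@H]21 | intermediate
24 | isopropylmagnesium chloride | CC(C)[Mg]Cl | starting material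
25 | 10-isopropyl C10=C1 alkene: 3α-CH3, 9α-H, C4 ethylene ketal, 6β-CH3, C7 dimethyl ketal, 8β-OTBS | CC(C)C1=CC[C@]2(C)C3(OCCO3)C[C@H](C)C(OC)(OC)[C@H](O[Si](C)(C)C(C)(C)C)[C@@H]21 | intermediate
26 | C7 ketone of 25 (C4 ethylene ketal kept) | CC(C)C1=CC[C@]2(C)C3(OCCO3)C[C@H](C)C(=O)[C@H](O[Si](C)(C)C(C)(C)C)[C@@H]21 | intermediate
27 | potassium C7(O)=C6 enolate of 26 | [K+].CC(C)C1=CC[C@]2(C)C3(OCCO3)CC(C)=C([O-])[C@H](O[Si](C)(C)C(C)(C)C)[C@@H]21 | intermediate
28 | C7 enol triflate (C6=C7) with C10=C1 isopropyl alkene, C4 ethylene ketal, 8β-OTBS | CC(C)C1=CC[C@]2(C)C3(OCCO3)CC(C)=C(OS(=O)(=O)C(F)(F)F)[C@H](O[Si](C)(C)C(C)(C)C)[C@@H]21 | intermediate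
29 | 1α,10α-diol (10β-isopropyl) with C7 enol triflate, C4 ethylene ketal, 8β-OTBS | O[C@H]1C[C@]2(C)C3(OCCO3)CC(C)=C(OS(=O)(=O)C(F)(F)F)[C@H](O[Si](C)(C)C(C)(C)C)[C@@H]2[C@]1(O)C(C)C | intermediate
30 | 1α-acetate of 29 (10α-OH free) | CC(=O)O[C@H]1C[C@]2(C)C3(OCCO3)CC(C)=C(OS(=O)(=O)C(F)(F)F)[C@H](O[Si](C)(C)C(C)(C)C)[C@@H]2[C@]1(O)C(C)C | intermediate
31 | C4 ketone: 1α-OAc, 10α-OH, C7 enol triflate, 8β-OTBS | CC(=O)O[C@H]1C[C@]2(C)C(=O)CC(C)=C(OS(=O)(=O)C(F)(F)F)[C@H](O[Si](C)(C)C(C)(C)C)[C@@H]2[C@]1(O)C(C)C | intermediate
32 | C4 ketone with C6=C7 alkene: 1α-OAc, 10α-OH, 8β-OTBS | CC(=O)O[C@H]1C[C@]2(C)C(=O)CC(C)=C[C@H](O[Si](C)(C)C(C)(C)C)[C@@H]2[C@]1(O)C(C)C | intermediate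
33 | 8β-hydroxy C4 ketone: 1α-OAc, 10α-OH, C6=C7 | CC(=O)O[C@H]1C[C@]2(C)C(=O)CC(C)=C[C@H](O)[C@@H]2[C@]1(O)C(C)C | intermediate
34 | 4-[(tert-butyldimethylsilyl)oxy]benzaldehyde | CC(C)(C)[Si](C)(C)Oc1ccc(C=O)cc1 | starting material
35 | 1α-acetoxy-4α,10α-dihydroxy-10β-isopropyl-3α,6-dimethyl-cis-bicyclo[5.3.0]dec-6-en-8β-yl 4-[(tert-butyldimethylsilyl)oxy]benzoate | CC(=O)O[C@H]1C[C@]2(C)[C@@H](O)CC(C)=C[C@H](OC(=O)c3ccc(O[Si](C)(C)C(C)(C)C)cc3)[C@@H]2[C@]1(O)C(C)C | intermediate
36 | 1α-acetoxy-4α,10α-dihydroxy-10β-isopropyl-3α,6-dimethyl-cis-bicyclo[5.3.0]dec-6-en-8β-yl 4-hydroxybenzoate (CNP0146780.2) | CC(=O)O[C@H]1C[C@]2(C)[C@@H](O)CC(C)=C[C@H](OC(=O)c3ccc(O)cc3)[C@@H]2[C@]1(O)C(C)C | target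

**Step count and risks**

Total step count: 24. Longest linear sequence: 24 steps (1 → 36).

Steps most likely to fail:

1. Step 23 (proposed new method). What may go wrong: the hydride shift from the O8-bound hemiacetal to C4 is too slow through the seven-membered transition state, so that only reversible hemiacetal formation and Tishchenko dimerisation of the aldehyde take place. Fallback with known chemistry (reduction and acylation as separate events): starting from 33, hydroxyl-directed reduction with Me4NBH(OAc)3 in MeCN/AcOH at −20 °C (Evans–Saksena reduction, hydride delivered from the O8-bound borohydride to the β face of C4) gives the 4α,8β-diol F1. Et3SiCl and imidazole at −20 °C silylate the more exposed 4α hydroxyl on the convex face to give the triethylsilyl ether F2. Esterification of the 8β hydroxyl with 4-[(tert-butyldimethylsilyl)oxy]benzoic acid (2,4,6-trichlorobenzoyl chloride, Et3N, DMAP, Yamaguchi conditions) gives the bis-silylated ester F3. HF·pyridine then removes both silyl groups and the sequence comes back to the route at 36.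

2. Step 13 (key step). What may go wrong: capture of the carbene by a ketal or silyl ether oxygen (ylide formation), insertion into the trans methyl, or transannular 1,6 insertion in place of 1,5 insertion into the cis methyl. Fallback (stabilised acceptor/acceptor carbene instead of the diazoketone): starting from 18, activation with carbonyldiimidazole and reaction with Mg(O2CCH2CO2Me)2 gives the methyl β-keto ester F4. Diazo transfer (4-acetamidobenzenesulfonyl azide, Et3N, MeCN) gives the α-diazo-β-keto ester F5. Rh2(OAc)4 in CH2Cl2 at reflux effects the same 1,5 insertion into the cis methyl with a carbene for which ylide formation is reversible, giving the 1-methoxycarbonyl cyclopentanone F6. Krapcho dealkoxycarbonylation (LiCl, wet DMSO, 130 °C) returns to the route at 21.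

3. Step 15. What may go wrong: β-hydride elimination or isomerisation at the isopropyl–iron stage, giving the reduced alkene or the n-propyl isomer, or attack of the Grignard reagent at sulfur with loss of the triflate. Fallback (two-step isopropenylation and hydrogenation): starting from 23, Suzuki–Miyaura coupling with isopropenylboronic acid pinacol ester (Pd(dppf)Cl2, K3PO4, dioxane/H2O, 60 °C) gives the isopropenyl diene F7. Hydrogenation with RhCl(PPh3)3 under H2 (1 atm, benzene) saturates only the 1,1-disubstituted alkene and comes back to the route at 25.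

**Further compounds**

F1 | step 23 | 4α,8β-diol: 1α-OAc, 10α-OH, 10β-isopropyl, C6=C7 | CC(=O)O[C@H]1C[C@]2(C)[C@@H](O)CC(C)=C[C@H](O)[C@@H]2[C@]1(O)C(C)C
F2 | step 23 | 4α-triethylsilyl ether of F1 (8β-OH free) | CC(=O)O[C@H]1C[C@]2(C)[C@@H](O[Si](CC)(CC)CC)CC(C)=C[C@H](O)[C@@H]2[C@]1(O)C(C)C
F3 | step 23 | 8β-(4-tert-butyldimethylsilyloxybenzoate) of F2 | CC(=O)O[C@H]1C[C@]2(C)[C@@H](O[Si](CC)(CC)CC)CC(C)=C[C@H](OC(=O)c3ccc(O[Si](C)(C)C(C)(C)C)cc3)[C@@H]2[C@]1(O)C(C)C
F4 | step 13 | methyl β-keto ester on C9 (homologue of 18; 6S,8R,9R) | CC1(C)[C@@H](C(=O)CC(=O)OC)[C@@H](O[Si](C)(C)C(C)(C)C)C(OC)(OC)[C@@H](C)CC12OCCO2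
F5 | step 13 | α-diazo-β-keto ester of F4 | CC1(C)[C@@H](C(=O)C(=[N+]=[N-])C(=O)OC)[C@@H](O[Si](C)(C)C(C)(C)C)C(OC)(OC)[C@@H](C)CC12OCCO2
F6 | step 13 | 1-methoxycarbonyl derivative of 21 (C1 epimerisable, not specified) | COC(=O)C1C[C@]2(C)C3(OCCO3)C[C@H](C)C(OC)(OC)[C@H](O[Si](C)(C)C(C)(C)C)[C@@H]2C1=O
F7 | step 15 | 10-isopropenyl C10=C1 diene (isopropenyl analogue of 25) | CC(=C)C1=CC[C@]2(C)C3(OCCO3)C[C@H](C)C(OC)(OC)[C@H](O[Si](C)(C)C(C)(C)C)[C@@H]21
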